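## Structural features

The target is a 1,2-dioxane (ring O1–O2–C3–C4–C5–C6). C3 carries CH2CO2H (C2, C1), C4 a methyl, and the fully substituted C6 a methyl plus the chain C7H2–C8H(CH3)–C9H2–C10(CH3)=C11H–C12(CH3)=C13H–C14H2–Ph with 10E,12E geometry. C3 and C4 are adjacent and trans, C4 and C6 are 1,3 on the ring, and C8 is 1,3 to C6 across C7. In the chair the C3 and C4 substituents and the C6 chain are equatorial and the C6 methyl is axial. The fragile groups are the O–O bond (phosphines, low-valent metals, strong nucleophiles, carbon radicals near O), the β-peroxy ester with its C3–H (retro-conjugate addition and Kornblum–DeLaMare cleavage under base), and the skipped, benzyl-capped diene (acids, cations). The real difficulty is C6: a tertiary C–OO centre is normally made through a planar radical or cation without facial bias, yet it must be fixed relative to C4 in the ring and C8 in the chain. The key step exploits this carbon: at the ketone oxidation level C6 becomes the cationic carbon of a ring peroxycarbenium ion (O1=C6+). Its half-chair is locked by the trans C3/C4 substituents, so a nucleophile must enter axially, and the axial C6 substituent of the target is the methyl. A second feature is a hidden local C2 symmetry: C4 and C8 have the same sense when viewed from C6 (CH3–C4H–C5H2–C6–C7H2–C8H–CH3), so one enantiomer of one building block can supply both.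

## Logic of the disconnections

24 ⇒ 23. The C1 acid is masked as its methyl ester until the end, because a free acid would consume the organometallic reagents of steps 11 and 13. The forward step must hydrolyse the ester without base-induced opening at C3.

23 ⇒ 17 + 22 (22 from 20, 20 from 18). The cut is C11–C12, the only sp2–sp2 single bond of the diene. Cutting here keeps the nucleophilic diene out of every cationic step, so 17 carries only an iodine-deactivated C10=C11 alkene. The gain is a four-carbon benzyl fragment available in one step from 18. The demands are a Pd coupling that tolerates the O–O bond and retains both alkene geometries, and a syn H–Zr addition to 18 that places the metal on the methyl-bearing carbon.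

17 ⇒ 15 via 16 (key disconnection). The cut is the C6–CH3 bond. The C6 stereocentre disappears: 15 may be any mixture of C6 epimers because both converge on the planar ion 16, and 15 leads straight back to an acyclic ketone. The demands are ionisation of the exocyclic C6–OMe bond and not of a ring bond, methyl transfer faster than O–O heterolysis, and axial delivery relayed from C4 and C3. In one sentence: the route is the axial C-methylation of the ring peroxycarbenium ion 16 generated from the epimer-mixed peroxyketal 15.

15 ⇒ 14 ⇒ 13. The cuts are C3–O2 (conjugate addition), C6–O1 and C6–OMe (peroxy-ketalisation). Both ring oxygens then come from one inorganic peroxide and the ring from a linear keto-enoate that holds only the two bought stereocentres. The demand is 3,4-trans closure (C3 set from C4).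

13 ⇒ 12 ⇒ 11. The cut is C2=C3 (olefination), with C3 and C6 adjusted from alcohol to carbonyl level in the same operation. The gain is a diol with no protecting groups. The demands are simultaneous oxidation of a 1,4-diol without lactol formation and no epimerisation at C4.

11 ⇒ 10 ⇒ 9 ⇒ 8. The cuts are C10–CH3 and C11–I, made together by syn-carbometalation of the C10≡C11 alkyne, then removal of both silyl groups. The gain is a stereodefined trisubstituted iodoalkene from a terminal alkyne. The step must run before any ketone or ester is present, so C6 is kept as a carbinol here.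

8 ⇒ 7 + 4. The cut is C6–C7 (Grignard addition to an aldehyde). C6 is oxidised later, so its configuration is irrelevant. The gain is two fragments of four and five carbons, each with one stereocentre.

7 ⇒ 6 ⇒ 5 ⇒ 1 and 4 ⇒ 3 ⇒ 2 ⇒ 1. The cuts are C9–C10 (sp3–sp alkylation at the oxygen terminus of 1, keeping the bromide for the later Grignard) and C5–C6 (formylation of the Grignard made at the bromine terminus of 1). Because of the local C2 symmetry about C6, both fragments need the same enantiomer, 1. The demand is chemoselective displacement of the triflate in 5 in the presence of the primary bromide.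

## Other disconnections considered

Alternative 1: (the first that comes to mind) cut C3–O2 by intramolecular conjugate addition of a C6 tertiary peroxide onto the enoate. The peroxide would come from cobalt-catalysed hydroperoxysilylation (Mukaiyama–Isayama) of the 1,1-disubstituted alkene A1, giving the silyl peroxide A2, followed by desilylation and cyclisation to 17. The C6–O bond would form by O2 capture of a planar tertiary radical flanked by two nearly identical CH2–CH(CH3) arms, so no facial preference can be expected. C6 would arise as both epimers, and half of the material would be discarded after every other stereocentre is in place. The step count is about the same, so the chosen plan is preferred only because it controls C6.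

Alternative 2: cut C3–C2 by adding the silyl ketene acetal of methyl acetate to the C3 peroxycarbenium ion from the aldehyde-derived peroxyacetal A3 (the same reaction family as the key step, at the other ring carbon), giving 17. This leaves C6 to be made beforehand by an uncontrolled route. The secondary peroxycarbenium ion is less stabilised than a ketone-derived one. Axial attack on the half-chair with the C4 methyl pseudo-equatorial would place the new C3 substituent axial, i.e. 3,4-cis, the wrong isomer. In the chosen plan the same stereoelectronic rule gives the required isomer.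

Key step: step 11

Remark: (R)-3-bromo-2-methylpropan-1-ol (1) and but-2-yn-1-ylbenzene (18) are taken as commercial, and the target is taken as the (3R,4S,6R,2′R,4′E,6′E) acid drawn in the SMILES.

## Steps

Step 1
Reactants: 1 (R)-3-bromo-2-methylpropan-1-ol
Product: 2 (R)-(3-bromo-2-methylpropoxy)(tert-butyl)dimethylsilane
Conditions: TBSCl, imidazole, CH2Cl2, 0 °C → rt
Reagents that add atoms: tert-butyldimethylsilyl chloride, CC(C)(C)[Si](C)(C)Cl
Why: Standard O-silylation of a primary alcohol; the stereocentre (later C4) is untouched.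

Step 2
Reactants: 2 (R)-(3-bromo-2-methylpropoxy)(tert-butyl)dimethylsilane
Product: 4 (S)-4-[(tert-butyldimethylsilyl)oxy]-3-methylbutanal, via Grignard reagent 3 (not isolated)
Conditions: Mg, THF, reflux; then DMF, 0 °C → rt; aq. NH4Cl
Reagents that add atoms: N,N-dimethylformamide, CN(C)C=O
Why: Grignard formation from a primary bromide and formylation with DMF (Bouveault aldehyde synthesis) add C6 as the aldehyde carbon; the silyl ether is γ to the metal and does not eliminate.

Step 3
Reactants: 1 (R)-3-bromo-2-methylpropan-1-ol
Product: 5 (R)-3-bromo-2-methylpropyl trifluoromethanesulfonate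
Conditions: Tf2O, pyridine, CH2Cl2, −78 → −30 °C; used crude
Reagents that add atoms: trifluoromethanesulfonic anhydride, O=S(=O)(OS(=O)(=O)C(F)(F)F)C(F)(F)F
Why: O-Triflation of a primary alcohol at low temperature gives a leaving group far more reactive than the bromide at the other terminus.

Step 4
Reactants: 5 (R)-3-bromo-2-methylpropyl trifluoromethanesulfonate
Product: 6 (R)-(5-bromo-4-methylpent-1-yn-1-yl)trimethylsilane
Conditions: TMS–C≡CH, n-BuLi, THF, −78 °C; then 5, DMPU, −78 → −20 °C
Reagents that add atoms: ethynyltrimethylsilane, C#C[Si](C)(C)C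
Why: SN2 alkylation of a lithium acetylide by a primary triflate forms C9–C10; the triflate should react much faster than the bromide, which is kept for step 5.

Step 5
Reactants: 6 (R)-(5-bromo-4-methylpent-1-yn-1-yl)trimethylsilane; 4 (S)-4-[(tert-butyldimethylsilyl)oxy]-3-methylbutanal
Product: 8 (2S,4RS,6R)-1-[(tert-butyldimethylsilyl)oxy]-2,6-dimethyl-9-(trimethylsilyl)non-8-yn-4-ol, via Grignard reagent 7 (not isolated)
Conditions: 6, Mg, THF, 45 °C; then 4, THF, −78 → 0 °C; aq. NH4Cl
Reagents that add atoms: none
Why: Grignard addition to an unhindered aldehyde forms C6–C7; the silylalkyne is inert to Mg, and the carbinol (C6) forms as both epimers, which is immaterial because it is oxidised in step 8.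

Step 6
Reactants: 8 (2S,4RS,6R)-1-[(tert-butyldimethylsilyl)oxy]-2,6-dimethyl-9-(trimethylsilyl)non-8-yn-4-ol
Product: 9 (2S,4RS,6R)-2,6-dimethylnon-8-yne-1,4-diol
Conditions: TBAF (2.5 equiv), THF, 0 °C → rt
Reagents that add atoms: none
Why: Fluoride removes the O-silyl and the C-silyl group in one operation and frees the terminal alkyne.

Step 7
Reactants: 9 (2S,4RS,6R)-2,6-dimethylnon-8-yne-1,4-diol
Product: 11 (2S,4RS,6R,8E)-9-iodo-2,6,8-trimethylnon-8-ene-1,4-diol, via alkenylalane 10 (not isolated)
Conditions: AlMe3 (5 equiv), Cp2ZrCl2 (0.5 equiv), CH2Cl2, 0 °C → rt; then I2, THF, −30 → 0 °C; aq. Rochelle salt/Na2S2O3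
Reagents that add atoms: trimethylaluminium, C[Al](C)C; iodine, II
Why: Zirconium-catalysed Negishi carboalumination adds CH3 and Al syn across the terminal alkyne (CH3 to the internal carbon C10), and iodinolysis with retention gives the E-iodoalkene; the two hydroxyls are carried as aluminium alkoxides.

Step 8
Reactants: 11 (2S,4RS,6R,8E)-9-iodo-2,6,8-trimethylnon-8-ene-1,4-diol
Product: 13 methyl (2E,4S,8R,10E)-11-iodo-4,8,10-trimethyl-6-oxoundeca-2,10-dienoate, via keto aldehyde 12 (not isolated)
Conditions: (COCl)2, DMSO, CH2Cl2, −78 °C; i-Pr2NEt, −78 → −20 °C; then Ph3P=CHCO2Me, −20 °C → rt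
Reagents that add atoms: methyl (triphenylphosphoranylidene)acetate, COC(=O)C=P(c1ccccc1)(c1ccccc1)c1ccccc1
Why: In the Swern oxidation both hydroxyls are activated as alkoxysulfonium ions before base is added, so the 1,4-diol should go to the keto aldehyde without passing through a lactol; the stabilised ylide then olefinates only the aldehyde (Wittig reaction, E-selective), and the cold hindered base protects the C4 stereocentre.

Step 9
Reactants: 13 methyl (2E,4S,8R,10E)-11-iodo-4,8,10-trimethyl-6-oxoundeca-2,10-dienoate
Product: 14 methyl (2E,4S,6RS,8R,10E)-6-hydroperoxy-11-iodo-6-methoxy-4,8,10-trimethylundeca-2,10-dienoate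
Conditions: urea·H2O2 (5 equiv), Sc(OTf)3 (10 mol %), MeOH, 0 °C → rt
Reagents that add atoms: hydrogen peroxide (as urea adduct), OO; methanol, CO
Why: Lewis-acid-catalysed peroxy-ketalisation of a dialkyl ketone: the methoxycarbenium ion formed in methanol is captured by H2O2; enoate and iodoalkene are inert, and C6 forms as both epimers, which does not matter.

Step 10
Reactants: 14 methyl (2E,4S,6RS,8R,10E)-6-hydroperoxy-11-iodo-6-methoxy-4,8,10-trimethylundeca-2,10-dienoate
Product: 15 methyl 2-[(3R,4S,6RS)-6-[(2R,4E)-5-iodo-2,4-dimethylpent-4-en-1-yl]-6-methoxy-4-methyl-1,2-dioxan-3-yl]acetate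
Conditions: Et2NH (0.3 equiv), CF3CH2OH, rt
Reagents that add atoms: none
Why: Intramolecular peroxy-Michael addition (6-exo-trig) closes the 1,2-dioxane; in the chair transition state with C4–H eclipsing the enoate, the C4 methyl and the developing CH2CO2Me are both equatorial, which gives 3,4-trans (3R), and the amine-mediated addition is reversible so the diequatorial isomer should accumulate.

Step 11
Reactants: 15 methyl 2-[(3R,4S,6RS)-6-[(2R,4E)-5-iodo-2,4-dimethylpent-4-en-1-yl]-6-methoxy-4-methyl-1,2-dioxan-3-yl]acetate
Product: 17 methyl 2-[(3R,4S,6R)-6-[(2R,4E)-5-iodo-2,4-dimethylpent-4-en-1-yl]-4,6-dimethyl-1,2-dioxan-3-yl]acetate, via peroxycarbenium ion 16 (not isolated)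
Conditions: AlMe3 (4 equiv), CH2Cl2, −78 °C; then TMSOTf (1.2 equiv), −78 → −40 °C; aq. Rochelle salt/NaHCO3
Reagents that add atoms: trimethylaluminium, C[Al](C)C
Why: Proposed new method: TMSOTf should silylate the more basic exocyclic methoxy oxygen of 15 and expel MeOSiMe3, so that both C6 epimers converge on the six-membered peroxycarbenium ion 16 (O1=C6+), which then takes a methyl group from Me3Al; the closest known reaction types are the Lewis-acid-mediated C-allylation and Mukaiyama-type alkylation of peroxycarbenium ions from cyclic alkoxy peroxyketals with allylsilanes and silyl ketene acetals, and the SN1 C-methylation of cyclic O,O-ketals and pyranosyl donors by Me3Al, which has also been applied to peroxide-containing trioxane acetals. No ring is closed; one C–C bond (C6–CH3) and one stereocentre (C6) are formed. In 16 the atoms C5, C6, O1 and O2 are coplanar, and the trans C3/C4 substituents hold the ring in the half-chair in which both are pseudo-equatorial. Attack along the axial trajectory on the face that leads directly to a chair (not a twist-boat) places the new methyl axial, 1,3-trans to the C4 methyl and 1,4-cis to the C3 side chain, which is the 6R configuration with the chain equatorial. The other half-chair (C3/C4 substituents pseudo-axial) would put the incoming methyl syn-axial to the C4 methyl, and an aluminium-bound C3 ester sits on the same face as the favoured trajectory. Three selectivities are needed: exocyclic C6–OMe ionisation over ring C6–O1 ionisation, which the higher basicity of the ether oxygen over a peroxide oxygen and the reversible reclosure of any ring-opened ion should secure; methyl transfer faster than Hock-type O–O heterolysis or loss of H5/H7, which −78 °C and excess Me3Al should secure; and no cation–olefin cyclisation, which is why the chain carries only the iodine-deactivated C10=C11 alkene at this stage. The ester and the alkenyl iodide are inert to Me3Al at this temperature.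

Step 12
Reactants: 18 but-2-yn-1-ylbenzene
Product: 20 [(2E)-3-iodobut-2-en-1-yl]benzene, via alkenylzirconocene 19 (not isolated)
Conditions: Cp2Zr(H)Cl (1.6 equiv), THF, rt → 50 °C; then I2, 0 °C
Reagents that add atoms: iodine, II
Why: Hydrozirconation adds H and Zr syn; with excess hydride the regioisomers equilibrate to put Zr on the less hindered, methyl-bearing carbon, and iodinolysis with retention gives the E-iodide (I trans to benzyl).

Step 13
Reactants: 20 [(2E)-3-iodobut-2-en-1-yl]benzene; 17 methyl 2-[(3R,4S,6R)-6-[(2R,4E)-5-iodo-2,4-dimethylpent-4-en-1-yl]-4,6-dimethyl-1,2-dioxan-3-yl]acetate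
Product: 23 methyl 2-[(3R,4S,6R)-4,6-dimethyl-6-[(2R,4E,6E)-2,4,6-trimethyl-8-phenylocta-4,6-dien-1-yl]-1,2-dioxan-3-yl]acetate, via alkenyllithium 21 (not isolated), via alkenylzinc chloride 22 (not isolated)
Conditions: 20 (1.5 equiv), t-BuLi (3 equiv), Et2O, −78 °C; ZnCl2, THF, −78 → 0 °C; then 17, Pd(PPh3)4 (5 mol %), THF, rt
Reagents that add atoms: none
Why: Iodine–lithium exchange and transmetalation to zinc retain the alkene geometry, and the Negishi coupling joins C11–C12 with retention at both alkenyl carbons to give the 10E,12E diene; an alkenylzinc halide at room temperature should leave the hindered dialkyl peroxide and the ester untouched.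

Step 14
Reactants: 23 methyl 2-[(3R,4S,6R)-4,6-dimethyl-6-[(2R,4E,6E)-2,4,6-trimethyl-8-phenylocta-4,6-dien-1-yl]-1,2-dioxan-3-yl]acetate
Product: 24 2-[(3R,4S,6R)-4,6-dimethyl-6-[(2R,4E,6E)-2,4,6-trimethyl-8-phenylocta-4,6-dien-1-yl]-1,2-dioxan-3-yl]acetic acid
Conditions: LiOH·H2O (3 equiv), THF/H2O 3:1, 0 °C → rt; then 1 M HCl to pH 3
Reagents that add atoms: lithium hydroxide, [Li+].[OH-]
Why: Saponification of a methyl ester; the carboxylate forms quickly and disfavours enolisation toward retro-conjugate addition, and no stereocentre is touched.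

## Compound list

1 | (R)-3-bromo-2-methylpropan-1-ol | OC[C@@H](C)CBr | starting material
2 | (R)-(3-bromo-2-methylpropoxy)(tert-butyl)dimethylsilane | BrC[C@H](C)CO[Si](C)(C)C(C)(C)C | intermediate
3 | (R)-{3-[(tert-butyldimethylsilyl)oxy]-2-methylpropyl}magnesium bromide | Br[Mg]C[C@H](C)CO[Si](C)(C)C(C)(C)C | intermediate
4 | (S)-4-[(tert-butyldimethylsilyl)oxy]-3-methylbutanal | O=CC[C@H](C)CO[Si](C)(C)C(C)(C)C | intermediate
5 | (R)-3-bromo-2-methylpropyl trifluoromethanesulfonate | FC(F)(F)S(=O)(=O)OC[C@@H](C)CBr | intermediate
6 | (R)-(5-bromo-4-methylpent-1-yn-1-yl)trimethylsilane | C[Si](C)(C)C#CC[C@@H](C)CBr | intermediate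
7 | [(2R)-2-methyl-5-(trimethylsilyl)pent-4-yn-1-yl]magnesium bromide | C[Si](C)(C)C#CC[C@@H](C)C[Mg]Br | intermediate
8 | (2S,4RS,6R)-1-[(tert-butyldimethylsilyl)oxy]-2,6-dimethyl-9-(trimethylsilyl)non-8-yn-4-ol | C[Si](C)(C)C#CC[C@@H](C)CC(O)C[C@H](C)CO[Si](C)(C)C(C)(C)C | intermediate
9 | (2S,4RS,6R)-2,6-dimethylnon-8-yne-1,4-diol | C#CC[C@@H](C)CC(O)C[C@H](C)CO | intermediate
10 | (E)-alkenyldimethylalane from syn-carboalumination of 9 (both hydroxyls as O–AlMe2) | C[Al](C)/C=C(\C)C[C@@H](C)CC(O[Al](C)C)C[C@H](C)CO[Al](C)C | intermediate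
11 | (2S,4RS,6R,8E)-9-iodo-2,6,8-trimethylnon-8-ene-1,4-diol | I/C=C(\C)C[C@@H](C)CC(O)C[C@H](C)CO | intermediate
12 | (2S,6R,8E)-9-iodo-2,6,8-trimethyl-4-oxonon-8-enal | I/C=C(\C)C[C@@H](C)CC(=O)C[C@H](C)C=O | intermediate
13 | methyl (2E,4S,8R,10E)-11-iodo-4,8,10-trimethyl-6-oxoundeca-2,10-dienoate | I/C=C(\C)C[C@@H](C)CC(=O)C[C@H](C)/C=C/C(=O)OC | intermediate
14 | methyl (2E,4S,6RS,8R,10E)-6-hydroperoxy-11-iodo-6-methoxy-4,8,10-trimethylundeca-2,10-dienoate | I/C=C(\C)C[C@@H](C)CC(OC)(OO)C[C@H](C)/C=C/C(=O)OC | intermediate
15 | methyl 2-[(3R,4S,6RS)-6-[(2R,4E)-5-iodo-2,4-dimethylpent-4-en-1-yl]-6-methoxy-4-methyl-1,2-dioxan-3-yl]acetate | I/C=C(\C)C[C@@H](C)CC1(OC)C[C@H](C)[C@@H](CC(=O)OC)OO1 | intermediate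
16 | ring peroxycarbenium ion (O1=C6+) derived from 15, as its triflate | I/C=C(\C)C[C@@H](C)CC=1C[C@H](C)[C@@H](CC(=O)OC)O[O+]=1.[O-]S(=O)(=O)C(F)(F)F | intermediate
17 | methyl 2-[(3R,4S,6R)-6-[(2R,4E)-5-iodo-2,4-dimethylpent-4-en-1-yl]-4,6-dimethyl-1,2-dioxan-3-yl]acetate | I/C=C(\C)C[C@@H](C)C[C@]1(C)C[C@H](C)[C@@H](CC(=O)OC)OO1 | intermediate
18 | but-2-yn-1-ylbenzene | CC#CCc1ccccc1 | starting material
19 | chlorobis(cyclopentadienyl)[(2E)-4-phenylbut-2-en-2-yl]zirconium | CC(=C\Cc1ccccc1)/[Zr](Cl)(C1C=CC=C1)C1C=CC=C1 | intermediate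
20 | [(2E)-3-iodobut-2-en-1-yl]benzene | CC(=C\Cc1ccccc1)/I | intermediate
21 | [(2Z)-4-phenylbut-2-en-2-yl]lithium (Li trans to benzyl) | CC(=C\Cc1ccccc1)/[Li] | intermediate
22 | [(2E)-4-phenylbut-2-en-2-yl]zinc chloride | CC(=C\Cc1ccccc1)/[Zn]Cl | intermediate
23 | methyl 2-[(3R,4S,6R)-4,6-dimethyl-6-[(2R,4E,6E)-2,4,6-trimethyl-8-phenylocta-4,6-dien-1-yl]-1,2-dioxan-3-yl]acetate | CC(=C\Cc1ccccc1)/C=C(\C)C[C@@H](C)C[C@]1(C)C[C@H](C)[C@@H](CC(=O)OC)OO1 | intermediate
24 | 2-[(3R,4S,6R)-4,6-dimethyl-6-[(2R,4E,6E)-2,4,6-trimethyl-8-phenylocta-4,6-dien-1-yl]-1,2-dioxan-3-yl]acetic acid | CC(=C\Cc1ccccc1)/C=C(\C)C[C@@H](C)C[C@]1(C)C[C@H](C)[C@@H](CC(=O)O)OO1 | target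

## Step count and least certain steps

Total step count: 14. Longest linear sequence: 11 steps (steps 3, 4, 5, 6, 7, 8, 9, 10, 11, 13, 14 from 1).

Step 11 (key step, proposed new method). The most likely failures are ionisation at the ring C6–O1 bond in place of the exocyclic C6–OMe bond, O–O heterolysis with 1,2-shift at the peroxycarbenium stage, methyl transfer from aluminium to a peroxide oxygen, and capture of the cation by the C10=C11 π-bond. All follow from the modest stabilisation of a peroxycarbenium ion and the oxophilicity of aluminium. The fallback sets out from 13 and uses known chemistry without stereocontrol at C6. Chemoselective addition of MeTiCl3 to the ketone (CH2Cl2, −78 → −30 °C) would give the tertiary alcohol methyl (2E,4S,6RS,8R,10E)-6-hydroxy-11-iodo-4,6,8,10-tetramethylundeca-2,10-dienoate F1. Acid-catalysed perhydrolysis (50 % H2O2, cat. H2SO4, Et2O, 0 °C) would give the tertiary hydroperoxide methyl (2E,4S,6RS,8R,10E)-6-hydroperoxy-11-iodo-4,6,8,10-tetramethylundeca-2,10-dienoate F2. Amine-mediated conjugate addition (Et2NH, CF3CH2OH) would then close the ring, and chromatographic removal of the C6 epimer brings the route back at 17.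

Step 10. Incomplete facial selectivity at C3 and base-induced Kornblum–DeLaMare cleavage at C3–H or retro-addition are the likely problems, because closure relies on an equatorial preference under reversible amine catalysis. The fallback sets out from 11 and moves the control element to allylic 1,3-strain in a Z acceptor. Swern oxidation as in step 8, then Still–Gennari olefination ((CF3CH2O)2P(O)CH2CO2Me, KHMDS, 18-crown-6, THF, −78 °C), would give methyl (2Z,4S,8R,10E)-11-iodo-4,8,10-trimethyl-6-oxoundeca-2,10-dienoate F3. Peroxy-ketalisation as in step 9 would give methyl (2Z,4S,6RS,8R,10E)-6-hydroperoxy-11-iodo-6-methoxy-4,8,10-trimethylundeca-2,10-dienoate F4. Its cis ester forces C4–H into the alkene plane, so a short, kinetically controlled closure with a weak base should deliver the same 3,4-trans product, and the route is rejoined at 15.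

Step 13 (with the regiochemistry of step 12). Reaction of the alkenylzinc or of Pd(0)/phosphine with the O–O bond, and carry-over of the minor hydrozirconation regioisomer into the diene, are the likely problems. The fallback sets out from 17 and uses a regiodefined stannane under neutral Stille conditions. Stannylcupration of but-2-yn-1-ol would give (2E)-3-(tributylstannyl)but-2-en-1-ol F5. Mesylation and LiBr would give [(2E)-4-bromobut-2-en-2-yl]tributylstannane F6. PhMgBr with catalytic CuI would give tributyl[(2E)-4-phenylbut-2-en-2-yl]stannane F7. Coupling of F7 with 17 (Pd2(dba)3, AsPh3, NMP, rt → 40 °C) returns to 23.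

Step 8. Over-oxidation through the lactol if the two hydroxyls of the 1,4-diol are not activated together, and epimerisation at C4 of the keto aldehyde, are the likely problems. The fallback sets out from 8 and unveils the two oxygens one after the other. K2CO3/MeOH would remove only the alkynyl silane to give (2S,4RS,6R)-1-[(tert-butyldimethylsilyl)oxy]-2,6-dimethylnon-8-yn-4-ol F8. Carboalumination/iodination as in step 7 would give (2S,4RS,6R,8E)-1-[(tert-butyldimethylsilyl)oxy]-9-iodo-2,6,8-trimethylnon-8-en-4-ol F9. Dess–Martin oxidation would give (2S,6R,8E)-1-[(tert-butyldimethylsilyl)oxy]-9-iodo-2,6,8-trimethylnon-8-en-4-one F10. HF·pyridine would give (2S,6R,8E)-1-hydroxy-9-iodo-2,6,8-trimethylnon-8-en-4-one F11. Parikh–Doering oxidation to 12 and the Wittig reaction of step 8 rejoin the route at 13.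

## Further compounds

F1 | step 11 | methyl (2E,4S,6RS,8R,10E)-6-hydroxy-11-iodo-4,6,8,10-tetramethylundeca-2,10-dienoate | I/C=C(\C)C[C@@H](C)CC(C)(O)C[C@H](C)/C=C/C(=O)OC
F2 | step 11 | methyl (2E,4S,6RS,8R,10E)-6-hydroperoxy-11-iodo-4,6,8,10-tetramethylundeca-2,10-dienoate | I/C=C(\C)C[C@@H](C)CC(C)(OO)C[C@H](C)/C=C/C(=O)OC
F3 | step 10 | methyl (2Z,4S,8R,10E)-11-iodo-4,8,10-trimethyl-6-oxoundeca-2,10-dienoate | I/C=C(\C)C[C@@H](C)CC(=O)C[C@H](C)/C=C\C(=O)OC
F4 | step 10 | methyl (2Z,4S,6RS,8R,10E)-6-hydroperoxy-11-iodo-6-methoxy-4,8,10-trimethylundeca-2,10-dienoate | I/C=C(\C)C[C@@H](C)CC(OC)(OO)C[C@H](C)/C=C\C(=O)OC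
F5 | step 13 | (2E)-3-(tributylstannyl)but-2-en-1-ol | CC(=C\CO)/[Sn](CCCC)(CCCC)CCCC
F6 | step 13 | [(2E)-4-bromobut-2-en-2-yl]tributylstannane | CC(=C\CBr)/[Sn](CCCC)(CCCC)CCCC
F7 | step 13 | tributyl[(2E)-4-phenylbut-2-en-2-yl]stannane | CC(=C\Cc1ccccc1)/[Sn](CCCC)(CCCC)CCCC
F8 | step 8 | (2S,4RS,6R)-1-[(tert-butyldimethylsilyl)oxy]-2,6-dimethylnon-8-yn-4-ol | C#CC[C@@H](C)CC(O)C[C@H](C)CO[Si](C)(C)C(C)(C)C
F9 | step 8 | (2S,4RS,6R,8E)-1-[(tert-butyldimethylsilyl)oxy]-9-iodo-2,6,8-trimethylnon-8-en-4-ol | I/C=C(\C)C[C@@H](C)CC(O)C[C@H](C)CO[Si](C)(C)C(C)(C)C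
F10 | step 8 | (2S,6R,8E)-1-[(tert-butyldimethylsilyl)oxy]-9-iodo-2,6,8-trimethylnon-8-en-4-one | I/C=C(\C)C[C@@H](C)CC(=O)C[C@H](C)CO[Si](C)(C)C(C)(C)C
F11 | step 8 | (2S,6R,8E)-1-hydroxy-9-iodo-2,6,8-trimethylnon-8-en-4-one | I/C=C(\C)C[C@@H](C)CC(=O)C[C@H](C)CO
A1 | alternative 1 | methyl (2E,4S,8S,10E)-11-iodo-4,8,10-trimethyl-6-methylideneundeca-2,10-dienoate | I/C=C(\C)C[C@@H](C)CC(=C)C[C@H](C)/C=C/C(=O)OC
A2 | alternative 1 | methyl (2E,4S,6RS,8R,10E)-11-iodo-4,6,8,10-tetramethyl-6-[(triethylsilyl)peroxy]undeca-2,10-dienoate | I/C=C(\C)C[C@@H](C)CC(C)(OO[Si](CC)(CC)CC)C[C@H](C)/C=C/C(=O)OC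
A3 | alternative 2 | (3RS,4S,6R)-6-[(2R,4E)-5-iodo-2,4-dimethylpent-4-en-1-yl]-3-methoxy-4,6-dimethyl-1,2-dioxane | I/C=C(\C)C[C@@H](C)C[C@]1(C)C[C@H](C)C(OC)OO1
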